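**Plan**

- Locants: O1, C2 and C3 lie in the five-membered furanone ring (ring B) fused to the phenol ring (ring A); C1', C2', C3' are the first chain carbons.
- Feature used: the C2 hemiketal OH and the C2'=C3' olefin flank the C1' methylene (a 3-en-1-ol array). This is what remains when the allylic C1'–O bond of a spiro alkenyloxirane across C2/C1' is replaced by C1'–H, and that oxirane is the epoxide of an exocyclic C2=C1' enone conjugated with the ring-B C3 carbonyl.
- Cuts, in retrosynthetic order: aryl O–H (from O–Si); C1'–H (from the oxirane C1'–O); the oxirane C2–O and C1'–O bonds (back to the C2=C1' dienone); C2=C1' (back to the benzofuranone CH2 and farnesal).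
- Forward: rings A and B are purchased; the chain is joined by aldol condensation; the spiro-oxirane is the only ring closed and is reopened at C1' by palladium-mediated hydride delivery before the phenol is unmasked.
- Stereochemistry: the single stereocentre C2 (R) is set in the catalytic asymmetric nucleophilic epoxidation and stays a ketal carbon until the oxirane is opened under buffered conditions; the 2'E and 6'E olefins come unchanged from (2E,6E)-farnesol.

Key step: step 4

Remark (configurational stability): the C2 hemiketal can open to the 1,2-diketone under base, so it is assumed stable only in neutral to weakly acidic media at or below room temperature, and base is excluded after step 4.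
Remark (sense of induction): the catalyst is taken from the cinchonine series; the facial sense is to be confirmed on the first run, and the pseudo-enantiomeric cinchonidinium salt gives the other face with no change to the route.

**Route**

Step 1
Reactants: 1 6-hydroxy-1-benzofuran-3(2H)-one
Product: 2 6-[(triisopropylsilyl)oxy]-1-benzofuran-3(2H)-one
Conditions: TIPSCl (1.1 equiv), imidazole (2 equiv), DMF, 0 °C to rt
Reagents that add atoms: triisopropylsilyl chloride, CC(C)[Si](Cl)(C(C)C)C(C)C
Why: Imidazole-mediated O-silylation of the phenol is a routine silyl ether formation, and under this weak base the C2 methylene is not enolised, so no enol silyl ether should form and no stereocentre is created.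

Step 2
Reactants: 3 (2E,6E)-farnesol
Product: 4 (2E,6E)-farnesal
Conditions: activated MnO2 (10 equiv), CH2Cl2, rt
Reagents that add atoms: none
Why: Heterogeneous MnO2 oxidation is selective for the allylic primary alcohol, stops at the aldehyde and should leave the 2E geometry and the two isolated olefins untouched, with no stereocentre created.

Step 3
Reactants: 2 6-[(triisopropylsilyl)oxy]-1-benzofuran-3(2H)-one; 4 (2E,6E)-farnesal
Product: 6 (2Z)-2-[(2E,6E)-3,7,11-trimethyldodeca-2,6,10-trien-1-ylidene]-6-[(triisopropylsilyl)oxy]-1-benzofuran-3(2H)-one, via aldol adduct 5 (not isolated)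
Conditions: 4 (1.3 equiv), neutral Al2O3, CH2Cl2, rt
Reagents that add atoms: none
Why: Aldol condensation (Knoevenagel type) of the acidic C2 methylene of a benzofuran-3(2H)-one with an aldehyde on neutral Al2O3 is the standard aurone synthesis and should extend to this β,β-disubstituted enal, whose substitution blocks Michael addition, the aldol 5 dehydrating on the surface to the thermodynamically preferred Z-alkylidene (chain cis to O1) so that no stereocentre remains.

Step 4
Reactants: 6 (2Z)-2-[(2E,6E)-3,7,11-trimethyldodeca-2,6,10-trien-1-ylidene]-6-[(triisopropylsilyl)oxy]-1-benzofuran-3(2H)-one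
Product: 7 (2R,3'R)-3'-[(1E,5E)-2,6,10-trimethylundeca-1,5,9-trien-1-yl]-6-[(triisopropylsilyl)oxy]-3H-spiro[1-benzofuran-2,2'-oxiran]-3-one
Conditions: N-[4-(trifluoromethyl)benzyl]cinchoninium bromide (10 mol%), cumene hydroperoxide (1.5 equiv), 1 M aq KOH (0.5 equiv), toluene, 0 °C
Reagents that add atoms: cumene hydroperoxide, CC(C)(OO)c1ccccc1
Why: The ammonium cation carries the cumylperoxide anion into toluene as a tight chiral ion pair, the peroxide oxygen adds to C1' (the β-carbon of the s-cis-locked exocyclic enone) to give a β-peroxy enolate, and the enolate carbon C2 then displaces cumyloxide from the inner peroxide oxygen, so that C1'–O forms first and C2–O second. The closest known reaction type is the asymmetric phase-transfer Weitz–Scheffer epoxidation of chalcones, of 2-arylidene-1-tetralones and -indanones, of isoflavones and of aurones with alkyl hydroperoxides, together with the α,β-selective nucleophilic epoxidation of dienones. The oxirane, the only ring closed in the route, forms by a 3-exo-tet displacement at oxygen. The new centre at C1' (3' of the spiro name) is controlled by the catalyst, whose cation blocks one face of the ion-paired enone so that oxygen enters on the face that is Re at C1'; the centre at C2 is controlled by the substrate, because ring closure is faster than rotation about C1'–C2 and keeps the chain anti to the C3 carbonyl, which converts the Z geometry into the 2R,3'R oxirane. The step needs 1,4- and not 1,6-addition, which the fully substituted C3' secures, and reaction at the enone only, which is secured because the three remaining trisubstituted olefins are not electrophilic and a peroxide anion does not attack them. Substoichiometric hydroxide that is converted into the bulky peroxide anion should leave the hindered aryl silyl ether intact, and of the two new centres only C2 is needed later.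

Step 5
Reactants: 7 (2R,3'R)-3'-[(1E,5E)-2,6,10-trimethylundeca-1,5,9-trien-1-yl]-6-[(triisopropylsilyl)oxy]-3H-spiro[1-benzofuran-2,2'-oxiran]-3-one
Product: 8 (2R)-2-hydroxy-2-[(2E,6E)-3,7,11-trimethyldodeca-2,6,10-trien-1-yl]-6-[(triisopropylsilyl)oxy]-1-benzofuran-3(2H)-one
Conditions: Pd(PPh3)4 (5 mol%), Bu3SnH (1.3 equiv, added slowly), AcOH (3 equiv), CH2Cl2, 0 °C to rt
Reagents that add atoms: none
Why: Zerovalent palladium ionises the allylic C1'–O bond of the alkenyloxirane (the quaternary C2–O bond cannot be attacked), acetic acid protonates the C2 oxyanion at once, and the π-allylpalladium acetate is reduced by hydride transfer from tin followed by C–H reductive elimination at the less substituted terminus C1' (palladium-catalysed allylic hydrogenolysis after Tsuji–Trost-type ionisation), which should keep the C2'=C3' olefin E and leave C2 untouched as R while the C1' stereocentre disappears as CH2.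

Step 6
Reactants: 8 (2R)-2-hydroxy-2-[(2E,6E)-3,7,11-trimethyldodeca-2,6,10-trien-1-yl]-6-[(triisopropylsilyl)oxy]-1-benzofuran-3(2H)-one
Product: 9 (2R)-2,6-dihydroxy-2-[(2E,6E)-3,7,11-trimethyldodeca-2,6,10-trien-1-yl]-1-benzofuran-3(2H)-one
Conditions: HF·pyridine, pyridine, THF, 0 °C; pH 5 buffer work-up
Reagents that add atoms: none
Why: Fluoride cleavage of the aryl Si–O bond with buffered HF·pyridine is a standard phenol desilylation that is neither basic nor strongly acidic, so the hemiketal at C2 should not open and its R configuration, the olefins and the ketone are expected to be preserved.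

**Compound list**

1 | 6-hydroxy-1-benzofuran-3(2H)-one | O=C1COc2cc(O)ccc12 | starting material
2 | 6-[(triisopropylsilyl)oxy]-1-benzofuran-3(2H)-one | O=C1COc2cc(O[Si](C(C)C)(C(C)C)C(C)C)ccc12 | intermediate
3 | (2E,6E)-farnesol, (2E,6E)-3,7,11-trimethyldodeca-2,6,10-trien-1-ol | CC(C)=CCC/C(C)=C/CC/C(C)=C/CO | starting material
4 | (2E,6E)-farnesal, (2E,6E)-3,7,11-trimethyldodeca-2,6,10-trienal | CC(C)=CCC/C(C)=C/CC/C(C)=C/C=O | intermediate
5 | aldol adduct, 2-[(2E,6E)-1-hydroxy-3,7,11-trimethyldodeca-2,6,10-trien-1-yl]-6-[(triisopropylsilyl)oxy]-1-benzofuran-3(2H)-one, diastereomer mixture, not isolated | CC(C)=CCC/C(C)=C/CC/C(C)=C/C(O)C1Oc2cc(O[Si](C(C)C)(C(C)C)C(C)C)ccc2C1=O | intermediate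
6 | (2Z)-2-[(2E,6E)-3,7,11-trimethyldodeca-2,6,10-trien-1-ylidene]-6-[(triisopropylsilyl)oxy]-1-benzofuran-3(2H)-one | CC(C)=CCC/C(C)=C/CC/C(C)=C/C=C1\Oc2cc(O[Si](C(C)C)(C(C)C)C(C)C)ccc2C1=O | intermediate
7 | (2R,3'R)-3'-[(1E,5E)-2,6,10-trimethylundeca-1,5,9-trien-1-yl]-6-[(triisopropylsilyl)oxy]-3H-spiro[1-benzofuran-2,2'-oxiran]-3-one | CC(C)=CCC/C(C)=C/CC/C(C)=C/[C@H]1O[C@@]12Oc3cc(O[Si](C(C)C)(C(C)C)C(C)C)ccc3C2=O | intermediate
8 | (2R)-2-hydroxy-2-[(2E,6E)-3,7,11-trimethyldodeca-2,6,10-trien-1-yl]-6-[(triisopropylsilyl)oxy]-1-benzofuran-3(2H)-one | CC(C)=CCC/C(C)=C/CC/C(C)=C/C[C@@]1(O)Oc2cc(O[Si](C(C)C)(C(C)C)C(C)C)ccc2C1=O | intermediate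
9 | (2R)-2,6-dihydroxy-2-[(2E,6E)-3,7,11-trimethyldodeca-2,6,10-trien-1-yl]-1-benzofuran-3(2H)-one | CC(C)=CCC/C(C)=C/CC/C(C)=C/C[C@@]1(O)Oc2cc(O)ccc2C1=O | target

**Step count**

Total: 6 steps. Longest linear sequence: 5 steps (1 → 2 → 6 → 7 → 8 → 9; the farnesol branch 3 → 4 joins at step 3 and is equally long).

**Steps most likely to fail**

1. Step 5. What may go wrong: hydride is transferred to the distal, fully substituted terminus C3' (giving the 1'-ene with a new C3' centre), or the π-allyl complex loses a β-hydrogen to give a diene. A formate donor was deliberately not chosen, because it characteristically places hydride on the more substituted allyl terminus. Fallback (sets out from 6, returns at 8): the order of events is reversed, hydrogen first and oxygen second. The C2=C1' enone bond of 6 is reduced in the 1,4-sense with [(Ph3P)CuH]6 (wet benzene, rt; the fully substituted C3' blocks 1,6-reduction) to give the C2–H ketone 2-[(2E,6E)-farnesyl]-6-[(triisopropylsilyl)oxy]-1-benzofuran-3(2H)-one F1, racemic at C2. F1 is deprotonated with KN(SiMe3)2 in THF at –78 °C and the tetrasubstituted enolate is hydroxylated with an enantiopure (camphorsulfonyl)oxaziridine (the antipode that gives 2R). The reaction is quenched with AcOH at –78 °C so that the hemiketal oxyanion is not left free, which should give 8 for step 6. Enantiocontrol then rests on the reagent and no longer on the oxirane, and the brief oxyanion stage is the weak point of this alternative.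

2. Step 4. What may go wrong: poor facial selectivity of the conjugate addition inside the ion pair, because the β-substituent is an alkenyl and not an aryl group and the push–pull enone reacts slowly, which gives the uncatalysed interfacial pathway time to compete. Fallback (sets out from 6, returns at 7): asymmetric induction is given up in favour of resolution. 6 is epoxidised without chiral catalyst and without water (t-BuOOH, DBU, CH2Cl2, 0 °C), which should give 7 together with its mirror image, the (2S,3'S)-spiro-oxirane F2. The two are separated by preparative chromatography on a cellulose tris(3,5-dimethylphenylcarbamate) phase, and 7 goes on to step 5.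

3. Step 6. What may go wrong: ring–chain equilibration of the hemiketal through the 1,2-diketone (loss of configurational purity at C2) once the acidic phenol is set free in a fluoride/pyridine medium, or incomplete Si–O cleavage if conditions are kept mild enough to avoid it. Fallback (sets out from 1, returns at 9): the silyl ether is replaced by an allyl ether that is removed in the palladium step, so that no separate deprotection exists. 1 is O-allylated (allyl bromide, K2CO3, acetone, rt) to 6-(allyloxy)-1-benzofuran-3(2H)-one F3. Condensation with 4 on neutral Al2O3 gives, through the aldol adduct F4 (not isolated), the (Z)-dienone F5. Epoxidation under the conditions of step 4 (the allyl ether is inert to base and peroxide) gives the (2R,3'R)-spiro-oxirane F6. Pd(PPh3)4, Bu3SnH (2.6 equiv) and AcOH in CH2Cl2 then open the oxirane to the allyl-protected hemiketal F7 (not isolated) and, in the same flask, cleave the aryl allyl ether as propene, giving 9 directly.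

**Further compounds**

F1 | step 5 | 2-[(2E,6E)-3,7,11-trimethyldodeca-2,6,10-trien-1-yl]-6-[(triisopropylsilyl)oxy]-1-benzofuran-3(2H)-one (racemic) | CC(C)=CCC/C(C)=C/CC/C(C)=C/CC1Oc2cc(O[Si](C(C)C)(C(C)C)C(C)C)ccc2C1=O
F2 | step 4 | (2S,3'S)-3'-[(1E,5E)-2,6,10-trimethylundeca-1,5,9-trien-1-yl]-6-[(triisopropylsilyl)oxy]-3H-spiro[1-benzofuran-2,2'-oxiran]-3-one (enantiomer of 7) | CC(C)=CCC/C(C)=C/CC/C(C)=C/[C@@H]1O[C@]12Oc3cc(O[Si](C(C)C)(C(C)C)C(C)C)ccc3C2=O
F3 | step 6 | 6-(allyloxy)-1-benzofuran-3(2H)-one | O=C1COc2cc(OCC=C)ccc12
F4 | step 6 | 6-(allyloxy)-2-[(2E,6E)-1-hydroxy-3,7,11-trimethyldodeca-2,6,10-trien-1-yl]-1-benzofuran-3(2H)-one (aldol adduct, not isolated) | CC(C)=CCC/C(C)=C/CC/C(C)=C/C(O)C1Oc2cc(OCC=C)ccc2C1=O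
F5 | step 6 | (2Z)-6-(allyloxy)-2-[(2E,6E)-3,7,11-trimethyldodeca-2,6,10-trien-1-ylidene]-1-benzofuran-3(2H)-one | CC(C)=CCC/C(C)=C/CC/C(C)=C/C=C1\Oc2cc(OCC=C)ccc2C1=O
F6 | step 6 | (2R,3'R)-6-(allyloxy)-3'-[(1E,5E)-2,6,10-trimethylundeca-1,5,9-trien-1-yl]-3H-spiro[1-benzofuran-2,2'-oxiran]-3-one | CC(C)=CCC/C(C)=C/CC/C(C)=C/[C@H]1O[C@@]12Oc3cc(OCC=C)ccc3C2=O
F7 | step 6 | (2R)-6-(allyloxy)-2-hydroxy-2-[(2E,6E)-3,7,11-trimethyldodeca-2,6,10-trien-1-yl]-1-benzofuran-3(2H)-one (not isolated) | CC(C)=CCC/C(C)=C/CC/C(C)=C/C[C@@]1(O)Oc2cc(OCC=C)ccc2C1=O
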